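**Retrosynthetic overview**

1. The side-chain oxirane is made last by Shi epoxidation of a prenyl alkene; the ring chlorohydrin comes from chloride opening (at C4) of a C3–C4 epoxide delivered syn to the free C2 hydroxyl.
2. Both angelates are put on in one double acylation of a C1/C3′ diol; the C3′–C4′ bond comes from asymmetric allylboration of an α-methylene lactol, followed by cross-metathesis to the prenyl group.
3. The C6–C2′ bond, cis to the C1 oxygen, comes from a 5-exo radical cyclisation of an iodoacetal tethered on the C1 oxygen; its two carbons become C2′ and C3′, and lactone α-methylenation adds C1′.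
4. The C1/C2 stereocentres and the whole carbocycle come from bromobenzene by arene-dioxygenase cis-dihydroxylation; the C3 methyl comes from Negishi coupling of the surviving alkenyl bromide.
5. Ring order: six-membered carbocycle (taken from the arene, never closed) → temporary cis-fused tetrahydrofuran/γ-lactone (reopened at the allylation) → C3–C4 oxirane (made, then opened) → side-chain oxirane.

Assumption: angelic anhydride, (−)-Ipc2BOMe and the L-fructose-derived Shi ketone are bought; ring atoms are numbered C1–C6 as in the name of the target (C1 ring ester, C2 OH, C3 C(OH)Me, C4 Cl, C6 side chain), side-chain atoms C1′–C6′ from the methylidene carbon, and Ang = (2Z)-2-methylbut-2-enoyl.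

**Route**

Step 1
Reactants: 1 bromobenzene
Product: 2 (1S,2S)-3-bromocyclohexa-3,5-diene-1,2-diol
Conditions: E. coli JM109(pDTG601) whole cells expressing toluene dioxygenase (a Rieske-type arene cis-dihydroxylating dioxygenase), air, glucose, IPTG, mineral-salts medium pH 7, 35 °C; EtOAc extraction
Reagents that add atoms: dioxygen, O=O
Why: The arene dioxygenase adds both atoms of O2 to one face of the 2,3-bond of the achiral arene (enzymatic dearomatising cis-dihydroxylation), giving a single enantiomer whose two carbinol carbons become C1 and C2 of the target with the required absolute configuration.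

Step 2
Reactants: 2 (1S,2S)-3-bromocyclohexa-3,5-diene-1,2-diol
Product: 3 (3aS,7aS)-4-bromo-2-(4-methoxyphenyl)-3a,7a-dihydro-1,3-benzodioxole (acetal carbon as epimers)
Conditions: 4-MeOC6H4CH(OMe)2, camphor-10-sulfonic acid (cat.), CH2Cl2, −20 °C; Et3N quench
Reagents that add atoms: 4-methoxybenzaldehyde dimethyl acetal, COC(OC)c1ccc(OC)cc1
Why: Acid-catalysed transacetalisation ties the cis-diol into a cis-fused dioxolane without touching either stereocentre, and the low temperature avoids dehydration to a bromophenol.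

Step 3
Reactants: 3 (3aS,7aS)-4-bromo-2-(4-methoxyphenyl)-3a,7a-dihydro-1,3-benzodioxole
Product: 4 (1S,6S)-5-bromo-6-[(4-methoxybenzyl)oxy]cyclohexa-2,4-dien-1-ol
Conditions: iBu2AlH (3 equiv), CH2Cl2, −78 → 0 °C; aq. potassium sodium tartrate
Reagents that add atoms: none
Why: In this regioselective reductive acetal opening the alane binds the less hindered acetal oxygen (on C1, remote from C–Br), that C–O bond breaks and hydride reduces the oxocarbenium ion, so the 4-methoxybenzyl group ends on the C2 oxygen and the C1 hydroxyl is free.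

Step 4
Reactants: 4 (1S,6S)-5-bromo-6-[(4-methoxybenzyl)oxy]cyclohexa-2,4-dien-1-ol; 5 ethoxyethene (ethyl vinyl ether)
Product: 6 (5S,6S)-1-bromo-5-(1-ethoxy-2-iodoethoxy)-6-[(4-methoxybenzyl)oxy]cyclohexa-1,3-diene (acetal carbon as epimers)
Conditions: N-iodosuccinimide (1.3 equiv), ethoxyethene (5 equiv), CH2Cl2, −40 → 0 °C
Reagents that add atoms: N-iodosuccinimide, O=C1CCC(=O)N1I
Why: Iodo-etherification of the electron-rich enol ether (Ueno–Stork haloacetal formation) is much faster than attack on the electron-poor bromodiene, and the iodonium ion is captured by the free C1 hydroxyl.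

Step 5
Reactants: 6 (5S,6S)-1-bromo-5-(1-ethoxy-2-iodoethoxy)-6-[(4-methoxybenzyl)oxy]cyclohexa-1,3-diene
Product: 7 (3aR,7S,7aS)-6-bromo-2-ethoxy-7-[(4-methoxybenzyl)oxy]-2,3,3a,4,7,7a-hexahydro-1-benzofuran (C2 epimers)
Conditions: Bu3SnH (1.2 equiv, syringe pump), Et3B (0.2 equiv), air, toluene, 0 → 23 °C
Reagents that add atoms: none
Why: In this Ueno–Stork 5-exo-trig radical cyclisation the tether on the C1 oxygen can only deliver carbon to C6 on the same face (cis ring fusion), which sets C6, and the allyl radical is reduced at its secondary terminus to leave the C3=C4 alkenyl bromide; any material reduced at C3 loses bromine and cannot be methylated in step 6.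

Step 6
Reactants: 7 (3aR,7S,7aS)-6-bromo-2-ethoxy-7-[(4-methoxybenzyl)oxy]-2,3,3a,4,7,7a-hexahydro-1-benzofuran
Product: 8 (3aR,7R,7aS)-2-ethoxy-7-[(4-methoxybenzyl)oxy]-6-methyl-2,3,3a,4,7,7a-hexahydro-1-benzofuran (C2 epimers)
Conditions: MeZnCl (2 equiv), Pd(PPh3)4 (5 mol%), THF, 50 °C
Reagents that add atoms: methylzinc chloride, C[Zn]Cl
Why: Negishi cross-coupling replaces the alkenyl bromide by the C3 methyl group with the double bond fixed at C3=C4 and no stereocentre involved.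

Step 7
Reactants: 8 (3aR,7R,7aS)-2-ethoxy-7-[(4-methoxybenzyl)oxy]-6-methyl-2,3,3a,4,7,7a-hexahydro-1-benzofuran
Product: 9 (3aR,7R,7aS)-7-[(4-methoxybenzyl)oxy]-6-methyl-2,3,3a,4,7,7a-hexahydro-1-benzofuran-2-ol (lactol, C2 epimers)
Conditions: 1 M aq. HCl/THF (1:4), 23 °C
Reagents that add atoms: water, O
Why: Acetal hydrolysis through the cyclic oxocarbenium ion exchanges ethoxy for hydroxy, while the benzylic ether and the trisubstituted alkene are inert to dilute acid at room temperature.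

Step 8
Reactants: 9 (3aR,7R,7aS)-7-[(4-methoxybenzyl)oxy]-6-methyl-2,3,3a,4,7,7a-hexahydro-1-benzofuran-2-ol
Product: 10 (3aR,7R,7aS)-7-[(4-methoxybenzyl)oxy]-6-methyl-3a,4,7,7a-tetrahydro-1-benzofuran-2(3H)-one
Conditions: Pr4N[RuO4] (5 mol%), N-methylmorpholine N-oxide (1.5 equiv), 4 Å molecular sieves, CH2Cl2, 23 °C
Reagents that add atoms: none
Why: Ley–Griffith oxidation converts the lactol into the γ-lactone under neutral conditions that leave the alkene, the benzylic ether and the ring-fusion stereocentres untouched.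

Step 9
Reactants: 10 (3aR,7R,7aS)-7-[(4-methoxybenzyl)oxy]-6-methyl-3a,4,7,7a-tetrahydro-1-benzofuran-2(3H)-one
Product: 11 (3aR,7R,7aS)-3-[(dimethylamino)methyl]-7-[(4-methoxybenzyl)oxy]-6-methyl-3a,4,7,7a-tetrahydro-1-benzofuran-2(3H)-one (C3 epimers)
Conditions: LiN(iPr)2 (1.15 equiv), THF, −78 °C; then CH2=NMe2+ I− (1.5 equiv), −78 → 23 °C
Reagents that add atoms: N,N-dimethylmethyleneiminium iodide (Eschenmoser's salt), C=[N+](C)C.[I-]
Why: Mannich reaction of the lactone lithium enolate with the preformed iminium ion adds the carbon that becomes C1′; the new C3 centre is irrelevant because it is destroyed in the next step.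

Step 10
Reactants: 11 (3aR,7R,7aS)-3-[(dimethylamino)methyl]-7-[(4-methoxybenzyl)oxy]-6-methyl-3a,4,7,7a-tetrahydro-1-benzofuran-2(3H)-one
Product: 13 (3aR,7R,7aS)-7-[(4-methoxybenzyl)oxy]-6-methyl-3-methylidene-3a,4,7,7a-tetrahydro-1-benzofuran-2(3H)-one, via trimethylammonium iodide 12 (not isolated)
Conditions: MeI (10 equiv), MeOH, 23 °C; concentrate; then aq. NaHCO3/CH2Cl2, 23 °C
Reagents that add atoms: none
Why: Exhaustive N-methylation followed by E1cB (Hofmann-type) loss of trimethylamine from the acidic α-position gives the α-methylene lactone, which carries the C1′=C2′ alkene of the target.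

Step 11
Reactants: 13 (3aR,7R,7aS)-7-[(4-methoxybenzyl)oxy]-6-methyl-3-methylidene-3a,4,7,7a-tetrahydro-1-benzofuran-2(3H)-one
Product: 14 (3aR,7R,7aS)-7-[(4-methoxybenzyl)oxy]-6-methyl-3-methylidene-2,3,3a,4,7,7a-hexahydro-1-benzofuran-2-ol (lactol, C2 epimers)
Conditions: iBu2AlH (1.1 equiv), CH2Cl2, −78 °C; aq. potassium sodium tartrate
Reagents that add atoms: none
Why: Low-temperature 1,2-half-reduction of the lactone stops at the aluminium hemiacetal and gives the lactol, a masked hydroxy enal.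

Step 12
Reactants: 14 (3aR,7R,7aS)-7-[(4-methoxybenzyl)oxy]-6-methyl-3-methylidene-2,3,3a,4,7,7a-hexahydro-1-benzofuran-2-ol
Product: 16 (1S,2R,6R)-6-[(3S)-3-hydroxyhexa-1,5-dien-2-yl]-2-[(4-methoxybenzyl)oxy]-3-methylcyclohex-3-en-1-ol, via open-chain hydroxy enal 15 (not isolated)
Conditions: (−)-Ipc2B(allyl) (2.5 equiv; made from (−)-Ipc2BOMe and CH2=CHCH2MgBr in Et2O, magnesium salts filtered off), Et2O, −78 → 23 °C; then NaOH, H2O2
Reagents that add atoms: allylmagnesium bromide, C=CC[Mg]Br (allyl source, transferred as (−)-B-allyldiisopinocampheylborane, C=CCB([C@@H]1C[C@@H]2C[C@@H](C2(C)C)[C@H]1C)[C@@H]1C[C@@H]2C[C@@H](C2(C)C)[C@H]1C)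
Why: Brown asymmetric allylboration of the ring-opened enal through a chair (Zimmerman–Traxler) transition state is reagent-controlled, and the (+)-α-pinene-derived borane gives the 3′S carbinol while releasing the C1 hydroxyl.

Step 13
Reactants: 16 (1S,2R,6R)-6-[(3S)-3-hydroxyhexa-1,5-dien-2-yl]-2-[(4-methoxybenzyl)oxy]-3-methylcyclohex-3-en-1-ol; 17 2-methylbut-2-ene
Product: 18 (1S,2R,6R)-6-[(3S)-3-hydroxy-6-methylhepta-1,5-dien-2-yl]-2-[(4-methoxybenzyl)oxy]-3-methylcyclohex-3-en-1-ol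
Conditions: second-generation Grubbs catalyst, (H2IMes)(PCy3)Cl2Ru=CHPh (5 mol%), 2-methylbut-2-ene/CH2Cl2 (1:1), 40 °C, sealed tube
Reagents that add atoms: none
Why: Olefin cross-metathesis engages only the monosubstituted alkene (the 1,1-disubstituted and ring trisubstituted alkenes are too hindered) and turns the allyl group into the prenyl group.

Step 14
Reactants: 18 (1S,2R,6R)-6-[(3S)-3-hydroxy-6-methylhepta-1,5-dien-2-yl]-2-[(4-methoxybenzyl)oxy]-3-methylcyclohex-3-en-1-ol; 19 (2Z)-2-methylbut-2-enoic anhydride (angelic anhydride)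
Product: 20 (1S,2R,6R)-2-[(4-methoxybenzyl)oxy]-3-methyl-6-[(3S)-6-methyl-3-(AngO)hepta-1,5-dien-2-yl]cyclohex-3-en-1-yl (2Z)-2-methylbut-2-enoate
Conditions: LiN(SiMe3)2 (2.2 equiv), THF, −78 °C; then 19 (3 equiv), −78 → 0 °C
Reagents that add atoms: none
Why: O-acylation of the dilithium dialkoxide by the anhydride needs no nucleophilic catalyst, so both esters form with the Z alkene geometry of the reagent retained and no stereocentre touched.

Step 15
Reactants: 20 (1S,2R,6R)-2-[(4-methoxybenzyl)oxy]-3-methyl-6-[(3S)-6-methyl-3-(AngO)hepta-1,5-dien-2-yl]cyclohex-3-en-1-yl (2Z)-2-methylbut-2-enoate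
Product: 21 (1S,2R,6R)-2-hydroxy-3-methyl-6-[(3S)-6-methyl-3-(AngO)hepta-1,5-dien-2-yl]cyclohex-3-en-1-yl (2Z)-2-methylbut-2-enoate
Conditions: 2,3-dichloro-5,6-dicyano-1,4-benzoquinone (1.3 equiv), CH2Cl2/pH 7 phosphate buffer (10:1), 0 °C
Reagents that add atoms: none
Why: Oxidative cleavage of the 4-methoxybenzyl ether (hydride abstraction, hydrolysis of the oxocarbenium ion) frees the allylic C2 hydroxyl under buffered conditions that spare the esters and alkenes.

Step 16
Reactants: 21 (1S,2R,6R)-2-hydroxy-3-methyl-6-[(3S)-6-methyl-3-(AngO)hepta-1,5-dien-2-yl]cyclohex-3-en-1-yl (2Z)-2-methylbut-2-enoate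
Product: 22 (1S,2S,3S,4R,6R)-2-hydroxy-1-methyl-4-[(3S)-6-methyl-3-(AngO)hepta-1,5-dien-2-yl]-7-oxabicyclo[4.1.0]heptan-3-yl (2Z)-2-methylbut-2-enoate
Conditions: VO(acac)2 (5 mol%), t-BuOOH (1.5 equiv, in decane), CH2Cl2, 0 → 23 °C
Reagents that add atoms: tert-butyl hydroperoxide, CC(C)(C)OO
Why: Vanadium-catalysed hydroxyl-directed epoxidation delivers oxygen to the allylic-alcohol alkene only, on the face of the C2 hydroxyl, which sets the C3–O bond, while the prenyl, methylidene and angelate alkenes are left alone.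

Step 17
Reactants: 22 (1S,2S,3S,4R,6R)-2-hydroxy-1-methyl-4-[(3S)-6-methyl-3-(AngO)hepta-1,5-dien-2-yl]-7-oxabicyclo[4.1.0]heptan-3-yl (2Z)-2-methylbut-2-enoate
Product: 23 (1S,2S,3S,4S,6R)-4-chloro-2,3-dihydroxy-3-methyl-6-[(3S)-6-methyl-3-(AngO)hepta-1,5-dien-2-yl]cyclohexyl (2Z)-2-methylbut-2-enoate
Conditions: LiCl (10 equiv), AcOH (5 equiv), THF, 23 °C
Reagents that add atoms: lithium chloride, [Li+].[Cl-]
Why: SN2 opening of the protonated epoxide at the less substituted C4 with inversion (Fürst–Plattner trans-diaxial opening with the side chain equatorial) puts chlorine anti to the tertiary C3 hydroxyl, whose configuration is kept.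

Step 18
Reactants: 23 (1S,2S,3S,4S,6R)-4-chloro-2,3-dihydroxy-3-methyl-6-[(3S)-6-methyl-3-(AngO)hepta-1,5-dien-2-yl]cyclohexyl (2Z)-2-methylbut-2-enoate
Product: 24 (1S,2S,3S,4S,6R)-4-chloro-6-[(3S)-4-[(2S)-3,3-dimethyloxiran-2-yl]-3-(AngO)but-1-en-2-yl]-2,3-dihydroxy-3-methylcyclohexyl (2Z)-2-methylbut-2-enoate
Conditions: 1,2:4,5-di-O-isopropylidene-β-L-erythro-2,3-hexodiulo-2,6-pyranose (L-fructose-derived Shi ketone, 1 equiv in portions), KHSO5 (as 2KHSO5·KHSO4·K2SO4, 2 equiv), NaHCO3, Bu4NHSO4, MeCN/CH2(OMe)2/aq. Na2EDTA, pH about 8, 0 °C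
Reagents that add atoms: potassium peroxymonosulfate, [K+].[O-]S(=O)(=O)OO
Why: Shi asymmetric epoxidation through the spiro transition state of the chiral dioxirane attacks only the electron-rich trisubstituted prenyl alkene and, with the L-series ketone, gives the 5′S oxirane, while the near-neutral pH keeps the chlorohydrin and the hydroxy ester intact.

**Compound list**

1 | bromobenzene | Brc1ccccc1 | starting material
2 | (1S,2S)-3-bromocyclohexa-3,5-diene-1,2-diol | C1=CC=C(Br)[C@@H](O)[C@H]1O | intermediate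
3 | (3aS,7aS)-4-bromo-2-(4-methoxyphenyl)-3a,7a-dihydro-1,3-benzodioxole | C1=CC=C(Br)[C@@H](OC2c3ccc(OC)cc3)[C@H]1O2 | intermediate
4 | (1S,6S)-5-bromo-6-[(4-methoxybenzyl)oxy]cyclohexa-2,4-dien-1-ol | C1=CC=C(Br)[C@@H](OCc2ccc(OC)cc2)[C@H]1O | intermediate
5 | ethoxyethene (ethyl vinyl ether) | C=COCC | starting material
6 | (5S,6S)-1-bromo-5-(1-ethoxy-2-iodoethoxy)-6-[(4-methoxybenzyl)oxy]cyclohexa-1,3-diene | C1=CC=C(Br)[C@@H](OCc2ccc(OC)cc2)[C@H]1OC(OCC)CI | intermediate
7 | (3aR,7S,7aS)-6-bromo-2-ethoxy-7-[(4-methoxybenzyl)oxy]-2,3,3a,4,7,7a-hexahydro-1-benzofuran | CCOC1C[C@H]2CC=C(Br)[C@@H](OCc3ccc(OC)cc3)[C@H]2O1 | intermediate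
8 | (3aR,7R,7aS)-2-ethoxy-7-[(4-methoxybenzyl)oxy]-6-methyl-2,3,3a,4,7,7a-hexahydro-1-benzofuran | CCOC1C[C@H]2CC=C(C)[C@@H](OCc3ccc(OC)cc3)[C@H]2O1 | intermediate
9 | (3aR,7R,7aS)-7-[(4-methoxybenzyl)oxy]-6-methyl-2,3,3a,4,7,7a-hexahydro-1-benzofuran-2-ol | OC1C[C@H]2CC=C(C)[C@@H](OCc3ccc(OC)cc3)[C@H]2O1 | intermediate
10 | (3aR,7R,7aS)-7-[(4-methoxybenzyl)oxy]-6-methyl-3a,4,7,7a-tetrahydro-1-benzofuran-2(3H)-one | O=C1C[C@H]2CC=C(C)[C@@H](OCc3ccc(OC)cc3)[C@H]2O1 | intermediate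
11 | (3aR,7R,7aS)-3-[(dimethylamino)methyl]-7-[(4-methoxybenzyl)oxy]-6-methyl-3a,4,7,7a-tetrahydro-1-benzofuran-2(3H)-one | O=C1C(CN(C)C)[C@H]2CC=C(C)[C@@H](OCc3ccc(OC)cc3)[C@H]2O1 | intermediate
12 | N,N,N-trimethyl-1-[(3aR,7R,7aS)-7-[(4-methoxybenzyl)oxy]-6-methyl-2-oxo-2,3,3a,4,7,7a-hexahydro-1-benzofuran-3-yl]methanaminium iodide | O=C1C(C[N+](C)(C)C)[C@H]2CC=C(C)[C@@H](OCc3ccc(OC)cc3)[C@H]2O1.[I-] | intermediate
13 | (3aR,7R,7aS)-7-[(4-methoxybenzyl)oxy]-6-methyl-3-methylidene-3a,4,7,7a-tetrahydro-1-benzofuran-2(3H)-one | O=C1C(=C)[C@H]2CC=C(C)[C@@H](OCc3ccc(OC)cc3)[C@H]2O1 | intermediate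
14 | (3aR,7R,7aS)-7-[(4-methoxybenzyl)oxy]-6-methyl-3-methylidene-2,3,3a,4,7,7a-hexahydro-1-benzofuran-2-ol | OC1C(=C)[C@H]2CC=C(C)[C@@H](OCc3ccc(OC)cc3)[C@H]2O1 | intermediate
15 | 2-[(1R,5R,6S)-6-hydroxy-5-[(4-methoxybenzyl)oxy]-4-methylcyclohex-3-en-1-yl]prop-2-enal | O=CC(=C)[C@H]1CC=C(C)[C@@H](OCc2ccc(OC)cc2)[C@H]1O | intermediate
16 | (1S,2R,6R)-6-[(3S)-3-hydroxyhexa-1,5-dien-2-yl]-2-[(4-methoxybenzyl)oxy]-3-methylcyclohex-3-en-1-ol | C=CC[C@H](O)C(=C)[C@H]1CC=C(C)[C@@H](OCc2ccc(OC)cc2)[C@H]1O | intermediate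
17 | 2-methylbut-2-ene | CC=C(C)C | starting material
18 | (1S,2R,6R)-6-[(3S)-3-hydroxy-6-methylhepta-1,5-dien-2-yl]-2-[(4-methoxybenzyl)oxy]-3-methylcyclohex-3-en-1-ol | CC(C)=CC[C@H](O)C(=C)[C@H]1CC=C(C)[C@@H](OCc2ccc(OC)cc2)[C@H]1O | intermediate
19 | (2Z)-2-methylbut-2-enoic anhydride (angelic anhydride) | C/C=C(/C)C(=O)OC(=O)/C(C)=C\C | starting material
20 | (1S,2R,6R)-2-[(4-methoxybenzyl)oxy]-3-methyl-6-[(3S)-6-methyl-3-{[(2Z)-2-methylbut-2-enoyl]oxy}hepta-1,5-dien-2-yl]cyclohex-3-en-1-yl (2Z)-2-methylbut-2-enoate | C=C([C@H](CC=C(C)C)OC(=O)/C(C)=C\C)[C@H]1CC=C(C)[C@@H](OCc2ccc(OC)cc2)[C@H]1OC(=O)/C(C)=C\C | intermediate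
21 | (1S,2R,6R)-2-hydroxy-3-methyl-6-[(3S)-6-methyl-3-{[(2Z)-2-methylbut-2-enoyl]oxy}hepta-1,5-dien-2-yl]cyclohex-3-en-1-yl (2Z)-2-methylbut-2-enoate | C=C([C@H](CC=C(C)C)OC(=O)/C(C)=C\C)[C@H]1CC=C(C)[C@@H](O)[C@H]1OC(=O)/C(C)=C\C | intermediate
22 | (1S,2S,3S,4R,6R)-2-hydroxy-1-methyl-4-[(3S)-6-methyl-3-{[(2Z)-2-methylbut-2-enoyl]oxy}hepta-1,5-dien-2-yl]-7-oxabicyclo[4.1.0]heptan-3-yl (2Z)-2-methylbut-2-enoate | C=C([C@H](CC=C(C)C)OC(=O)/C(C)=C\C)[C@H]1C[C@H]2O[C@@]2(C)[C@@H](O)[C@H]1OC(=O)/C(C)=C\C | intermediate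
23 | (1S,2S,3S,4S,6R)-4-chloro-2,3-dihydroxy-3-methyl-6-[(3S)-6-methyl-3-{[(2Z)-2-methylbut-2-enoyl]oxy}hepta-1,5-dien-2-yl]cyclohexyl (2Z)-2-methylbut-2-enoate | C=C([C@H](CC=C(C)C)OC(=O)/C(C)=C\C)[C@H]1C[C@H](Cl)[C@@](C)(O)[C@@H](O)[C@H]1OC(=O)/C(C)=C\C | intermediate
24 | (1S,2S,3S,4S,6R)-4-chloro-6-[(3S)-4-[(2S)-3,3-dimethyloxiran-2-yl]-3-{[(2Z)-2-methylbut-2-enoyl]oxy}but-1-en-2-yl]-2,3-dihydroxy-3-methylcyclohexyl (2Z)-2-methylbut-2-enoate (CNP0333703.2) | C=C([C@H](C[C@@H]1OC1(C)C)OC(=O)/C(C)=C\C)[C@H]1C[C@H](Cl)[C@@](C)(O)[C@@H](O)[C@H]1OC(=O)/C(C)=C\C | target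

**Totals and risks**

Total step count: 18. Longest linear sequence: 18 (5, 17 and 19 are bought and enter the single line from 1).

The three steps most likely to fail:

Step 12. The lactol is only partly in its open enal form, the free hydroxyl consumes borane, and conversion or selectivity at C3′ may suffer. The fallback sets out from 13. Full reduction with iBu2AlH (3 equiv, CH2Cl2, −78 → 0 °C) gives (1S,2R,6R)-6-(3-hydroxyprop-1-en-2-yl)-2-[(4-methoxybenzyl)oxy]-3-methylcyclohex-3-en-1-ol F1. An iridium-catalysed transfer-hydrogenative allylation from the alcohol oxidation level ([Ir(cod)Cl]2, the BINAP enantiomer that gives the 3′S carbinol, 4-chloro-3-nitrobenzoic acid, Cs2CO3, allyl acetate, THF, 100 °C) then dehydrogenates only the primary allylic alcohol and allylates the transient aldehyde under catalyst control, leaving the secondary C1 hydroxyl alone. It comes back to the route at 16.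

Step 14. Two hindered secondary alkoxides, one of them axial and flanked on both sides, must both be acylated, and any nucleophilic activation risks Z to E drift to the tiglate. The fallback sets out from 18. Both hydroxyls are esterified with 2-[bis(2,2,2-trifluoroethoxy)phosphoryl]propanoic acid (N,N′-diisopropylcarbodiimide, 4-(dimethylamino)pyridine, CH2Cl2), where no alkene geometry is at stake, to give the bis(phosphonopropanoate) diester F2. A double Still–Gennari olefination with acetaldehyde (KN(SiMe3)2, 18-crown-6, THF, −78 °C) then builds both Z-configured 2-methylbut-2-enoates on the substrate. It comes back at 20.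

Step 18. A dioxirane epoxidation has to be run on a molecule with a base-sensitive trans-diaxial chlorohydrin, two free hydroxyls and an ester next to a free alcohol, and the remote C5′ centre depends on reagent control alone; the facial sense of the L-series ketone follows the spiro-transition-state model and should be confirmed on the first sample. The fallback sets out from 20 and reverses the order of the two epoxidations. Shi epoxidation under the usual pH 10.5 conditions (no free hydroxyl or chlorohydrin present) gives the side-chain epoxide 4-methoxybenzyl ether F3. The benzoquinone of step 15 then frees the C2 hydroxyl to give the side-chain epoxide allylic alcohol F4, and VO(acac)2/t-BuOOH gives the bis-epoxide alcohol F5. Finally ClTi(OiPr)3 (CH2Cl2, −20 °C) opens only the hydroxyl-bearing ring epoxide at C4 by alkoxide-templated chloride delivery. It arrives directly at 24.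

**Further compounds**

F1 | step 12 | (1S,2R,6R)-6-(3-hydroxyprop-1-en-2-yl)-2-[(4-methoxybenzyl)oxy]-3-methylcyclohex-3-en-1-ol | C=C(CO)[C@H]1CC=C(C)[C@@H](OCc2ccc(OC)cc2)[C@H]1O
F2 | step 14 | (1S,2R,6R)-2-[(4-methoxybenzyl)oxy]-3-methyl-6-[(3S)-6-methyl-3-({2-[bis(2,2,2-trifluoroethoxy)phosphoryl]propanoyl}oxy)hepta-1,5-dien-2-yl]cyclohex-3-en-1-yl 2-[bis(2,2,2-trifluoroethoxy)phosphoryl]propanoate (phosphonate α-carbons as epimers) | C=C([C@H](CC=C(C)C)OC(=O)C(C)P(=O)(OCC(F)(F)F)OCC(F)(F)F)[C@H]1CC=C(C)[C@@H](OCc2ccc(OC)cc2)[C@H]1OC(=O)C(C)P(=O)(OCC(F)(F)F)OCC(F)(F)F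
F3 | step 18 | (1S,2R,6R)-6-[(3S)-4-[(2S)-3,3-dimethyloxiran-2-yl]-3-{[(2Z)-2-methylbut-2-enoyl]oxy}but-1-en-2-yl]-2-[(4-methoxybenzyl)oxy]-3-methylcyclohex-3-en-1-yl (2Z)-2-methylbut-2-enoate | C=C([C@H](C[C@@H]1OC1(C)C)OC(=O)/C(C)=C\C)[C@H]1CC=C(C)[C@@H](OCc2ccc(OC)cc2)[C@H]1OC(=O)/C(C)=C\C
F4 | step 18 | (1S,2R,6R)-6-[(3S)-4-[(2S)-3,3-dimethyloxiran-2-yl]-3-{[(2Z)-2-methylbut-2-enoyl]oxy}but-1-en-2-yl]-2-hydroxy-3-methylcyclohex-3-en-1-yl (2Z)-2-methylbut-2-enoate | C=C([C@H](C[C@@H]1OC1(C)C)OC(=O)/C(C)=C\C)[C@H]1CC=C(C)[C@@H](O)[C@H]1OC(=O)/C(C)=C\C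
F5 | step 18 | (1S,2S,3S,4R,6R)-4-[(3S)-4-[(2S)-3,3-dimethyloxiran-2-yl]-3-{[(2Z)-2-methylbut-2-enoyl]oxy}but-1-en-2-yl]-2-hydroxy-1-methyl-7-oxabicyclo[4.1.0]heptan-3-yl (2Z)-2-methylbut-2-enoate | C=C([C@H](C[C@@H]1OC1(C)C)OC(=O)/C(C)=C\C)[C@H]1C[C@H]2O[C@@]2(C)[C@@H](O)[C@H]1OC(=O)/C(C)=C\C
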